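**Retrosynthetic overview**
1. Numbering: ring A = C1–C5 and C10. Ring B = C5–C10. The γ-lactone is C10–C20(=O)–O–C6–C5. Ring C = C8, C9, C11=C12, C13, with Me on C8 and C12 and CO2Me on C13. Ring D is the δ-lactone C9–O–C15(=O)–C14–C13–C8. The same numbers are used in 1: C8 carries Me, C13 is the five-ring C=O, C9=C10 is the enone alkene, and C20 is the six-ring C=O.
2. Endgame: 28 ⇐ C3 ketone 23 by axial-selective hydride reduction, α-methylenation at C14 and acetylation. No ring is formed after 22.
3. Key cut: C3–C4 and C5–C10 are cut together, 22 ⇐ aldehyde acid 19. The enabling feature is that bond C5–C10 is shared by ring A, ring B and the γ-lactone. Cutting it leaves one seven-membered lactone, C10–C20(=O)–O–C6–C7–C8–C9, whose α-carbon C10 lies five atoms from C5 of a 2-methylprop-1-enyl group on C6. An extra carboxyl on C10 (C21) is the radical source and leaves as CO2.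
4. 19 ⇐ bicyclic enedione 1. Its five-membered ring is ring C. Its six-membered ring becomes the seven-membered lactone by Baeyer–Villiger oxidation. C10 is quaternised by deconjugative alkylation, C13 by carbonylation, 1,4-reduction and alkylation, and ring D is closed by iodolactonisation–elimination.
5. Ring order: C (present in 1) → seven-membered lactone (step 8, temporary) → D (step 12) → B and the γ-lactone, then A (all in step 15).

Key step: step 15

Remark on the chemistry: stereocentres that are erased later are drawn as the expected major isomer and have no consequence. These are C10 in 5–20, C12 in 6, C13 in 13, and the carbinol carbon C5 in 10 and 11.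

Step 1
Reactants: 1 (S)-7a-methyl-2,3,7,7a-tetrahydro-1H-indene-1,5(6H)-dione
Product: 2 C10-bromo enedione
Conditions: Br2, CH2Cl2, −10 °C; then NEt3, 0 °C
Reagents that add atoms: bromine, BrBr
Why: Bromine addition to the enone and amine-induced loss of HBr (α-bromination of an enone) functionalise the only vinylic C–H, C10, and leave the C8 stereocentre of the commercial enantiomer untouched.

Step 2
Reactants: 2 C10-bromo enedione
Product: 3 enedione C10-carboxylic acid 2-(trimethylsilyl)ethyl ester
Conditions: PdCl2(PPh3)2 (cat.), CO (3 bar), Me3SiCH2CH2OH, NEt3, DMF, 70 °C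
Reagents that add atoms: carbon monoxide, [C-]#[O+]; 2-(trimethylsilyl)ethanol, C[Si](C)(C)CCO
Why: Palladium-catalysed alkoxycarbonylation of the vinyl bromide puts the extra carboxyl carbon C21 on C10 as a fluoride-labile ester, which acidifies C11–H now and is the radical source in step 15.

Step 3
Reactants: 3 enedione C10-carboxylic acid 2-(trimethylsilyl)ethyl ester; 4 2-(2-bromoethyl)-1,3-dioxolane
Product: 5 C10-quaternary diketone with the alkene at C9=C11
Conditions: Cs2CO3, NaI (cat.), DMF, 50 °C
Reagents that add atoms: none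
Why: In this deconjugative α-alkylation of a vinylogous β-keto ester, carbonate removes the γ-proton at C11 and the extended enolate is alkylated at C10 anti to the C8 methyl, which makes C10 fully substituted, moves the alkene to C9=C11 and brings in C1–C3 with C3 masked as an acetal.

Step 4
Reactants: 5 C10-quaternary diketone with the alkene at C9=C11
Product: 6 C12-methyl diketone
Conditions: LiN(i-Pr)2, THF, −78 °C; MeI
Reagents that add atoms: iodomethane, CI
Why: In this enolate alkylation the C12 protons are both α to the C13 ketone and allylic, so they are removed first and the dienolate is methylated at its α-carbon C12 (configuration erased in step 5).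

Step 5
Reactants: 6 C12-methyl diketone
Product: 7 C13 dienyl triflate
Conditions: KN(SiMe3)2, THF, −78 to −20 °C; PhNTf2
Reagents that add atoms: N-phenylbis(trifluoromethanesulfonimide), O=S(=O)(N(c1ccccc1)S(=O)(=O)C(F)(F)F)C(F)(F)F
Why: Enol triflate formation under equilibrating conditions goes through the more stabilised C13 dienolate, conjugated with C11=C9, rather than the C20 enolate, and fixes the C13=C12 double bond.

Step 6
Reactants: 7 C13 dienyl triflate
Product: 8 methyl dienoate ketone
Conditions: Pd(OAc)2 (cat.), PPh3, CO (1 bar), MeOH, NEt3, DMF, 50 °C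
Reagents that add atoms: carbon monoxide, [C-]#[O+]; methanol, CO
Why: Palladium-catalysed methoxycarbonylation of the dienyl triflate attaches the methyl ester carbon to C13, a standard reaction of hindered cyclopentenyl triflates.

Step 7
Reactants: 8 methyl dienoate ketone; 9 2-methylpropanal
Product: 10 C6 aldol adduct
Conditions: LiN(i-Pr)2, THF, −78 °C; i-PrCHO; aqueous work-up
Reagents that add atoms: none
Why: In this directed aldol addition C6 is the only enolisable position of the C20 ketone, and the aldehyde is taken up anti to the axial C8 methyl so that the new side chain (C5, C4 and both methyls) is equatorial, which sets C6.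

Step 8
Reactants: 10 C6 aldol adduct
Product: 11 seven-membered hydroxy lactone
Conditions: Me3SiOOSiMe3, Me3SiOTf (cat.), CH2Cl2, −40 to −20 °C; aqueous work-up
Reagents that add atoms: bis(trimethylsilyl) peroxide, C[Si](C)(C)OO[Si](C)(C)C
Why: In this Baeyer–Villiger oxidation under aprotic conditions, which do not epoxidise alkenes, the secondary C6 migrates with retention in preference to the electron-poor quaternary C10, so oxygen enters between C20 and C6 and the six-membered ring becomes the seven-membered lactone.

Step 9
Reactants: 11 seven-membered hydroxy lactone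
Product: 12 seven-membered lactone bearing 2-methylprop-1-enyl on C6
Conditions: Burgess reagent, toluene, 70 °C
Reagents that add atoms: none
Why: Syn-elimination of the sulfamate ester (Burgess dehydration) removes the C5 hydroxyl towards the tertiary C4–H and should give the trisubstituted C5=C4 alkene rather than the enol ester.

Step 10
Reactants: 12 seven-membered lactone bearing 2-methylprop-1-enyl on C6
Product: 13 C12,C13-dihydro ester
Conditions: Cu(OAc)2 (cat.), 1,2-bis(diphenylphosphino)benzene (cat.), (EtO)2MeSiH, t-BuOH, toluene, 0 °C to rt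
Reagents that add atoms: none
Why: Copper hydride 1,4-reduction of the dienoate stops at the β-carbon because the δ-carbon C9 is flanked by two quaternary carbons, and hydride reaches C12 anti to the C8 methyl, which sets C12 with its hydrogen on that face (C13 is re-enolised in step 11).

Step 11
Reactants: 13 C12,C13-dihydro ester; 14 tert-butyl bromoacetate
Product: 15 C13-quaternary diester
Conditions: LiN(i-Pr)2, THF–DMPU, −78 to −40 °C; BrCH2CO2t-Bu
Reagents that add atoms: none
Why: In this ester enolate alkylation the methyl groups on C8 and C12 shield one face of the enolate, so the bromoacetate enters from the other face and sets the quaternary centre C13 with C14 anti to the C8 methyl.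

Step 12
Reactants: 15 C13-quaternary diester
Product: 17 tricyclic bis-lactone (rings C and D plus the seven-membered lactone), via C11 iodo lactone 16 (not isolated)
Conditions: I2, MeCN, 0 °C, dark; then DBU, toluene, 60 °C
Reagents that add atoms: none
Why: Iodolactonisation with loss of the tert-butyl group (6-exo, oxygen to the more substituted C9, anti addition) can deliver the carboxyl oxygen only from the face that carries C14, so it sets C9 and closes ring D without ever freeing a C9 alkoxide, and the E2 elimination then uses the anti-periplanar H12 to place the alkene at C11=C12, while the remote C5=C4 alkene has no internal nucleophile and is returned unchanged.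

Step 13
Reactants: 17 tricyclic bis-lactone (rings C and D plus the seven-membered lactone)
Product: 18 C21 carboxylic acid
Conditions: Bu4NF, THF, 0 °C; aqueous work-up
Reagents that add atoms: none
Why: Fluoride-induced β-elimination of the 2-(trimethylsilyl)ethyl ester frees the C21 acid under conditions that leave the methyl ester, both lactones and the acetal intact.

Step 14
Reactants: 18 C21 carboxylic acid
Product: 19 aldehyde acid
Conditions: p-TsOH·H2O (cat.), THF–H2O, 40 °C
Reagents that add atoms: water, O
Why: Mild acid-catalysed acetal hydrolysis unmasks the C3 aldehyde, since the tertiary C9–O bond sits at a bridgehead and cannot ionise and the temperature spares the allylic C6–O bond and the malonic-type acid.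

Step 15
Reactants: 19 aldehyde acid
Product: 22 pentacyclic C3 alcohol (both C3 epimers), via thiohydroxamate ester 20 (not isolated), via boron alkoxide 21 (not isolated)
Conditions: 1-hydroxypyridine-2(1H)-thione, DCC, CH2Cl2, 0 °C, dark; dilution with benzene (2 mM), BEt3 (large excess), trace air, visible light, 20 °C; then MeOH–H2O
Reagents that add atoms: none
Why: Proposed new method: under light the O-acyl thiohydroxamate 20 loses CO2 and gives the tertiary radical at C10, which adds to C5 of the 2-methylprop-1-enyl group; the tertiary radical formed at C4 adds to the aldehyde carbon C3, BEt3 captures the alkoxyl radical at boron and releases an ethyl radical that attacks the thiocarbonyl of the next molecule of 20, so the chain needs no hydrogen donor that could quench the carbon radicals early. The closest known reaction types are the decarboxylative radical chain of O-acyl thiohydroxamates (Barton decarboxylation) with an intervening cyclisation and the BEt3-mediated cyclisation of alkyl radicals onto aldehydes, and only their union in one chain is new. The first bond (C10–C5) is 5-exo-trig along C10–C20–O–C6–C5 and at the same time 6-exo-trig along C10–C9–C8–C7–C6–C5, so it turns the seven-membered lactone into the γ-lactone and ring B; the second bond (C4–C3) is 6-exo-trig onto C=O and closes ring A last. C10 and C5 are controlled by C6 and the ring system: the lactone bridge can span only the face of ring B on which C6 carries oxygen, which fixes C10, and in the chair-like transition state the CMe2 terminus points away from the C7–C8–C9 bridge, which places H5 axial and C4 equatorial (trans A/B); C4 becomes the gem-dimethyl quaternary carbon, and C3 is not controlled and is corrected in steps 16 and 17. The electrophilic C10 radical must choose the electron-rich C5=C4 alkene over C11=C12 and over the thiocarbonyl, which is secured by the s-cis ester geometry forced by the seven-membered ring, the polarity match and high dilution, and the reversible addition to C3=O must be made productive, which the large excess of BEt3 secures.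

Step 16
Reactants: 22 pentacyclic C3 alcohol (both C3 epimers)
Product: 23 pentacyclic C3 ketone
Conditions: Dess–Martin periodinane, CH2Cl2, rt
Reagents that add atoms: none
Why: Dess–Martin oxidation merges both C3 epimers into one ketone under neutral conditions.

Step 17
Reactants: 23 pentacyclic C3 ketone
Product: 24 axial C3 alcohol
Conditions: LiBH(s-Bu)3, THF, −78 °C; aqueous work-up
Reagents that add atoms: none
Why: In this bulky trialkylborohydride reduction of a 4,4-dimethylcyclohexanone, hydride enters along the equatorial trajectory and gives the axial C3 alcohol, while esters and lactones are inert at low temperature.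

Step 18
Reactants: 24 axial C3 alcohol
Product: 27 α-methylene lactone alcohol (deacetyl target), via Mannich base 25 (not isolated), via trimethylammonium iodide 26 (not isolated)
Conditions: LiN(i-Pr)2 (2.2 equiv), THF, −78 °C; CH2=NMe2+ I−; aqueous work-up; MeI, MeOH; DBU, CH2Cl2
Reagents that add atoms: dimethyl(methylidene)ammonium iodide, C=[N+](C)C.[I-]
Why: In this α-methylenation through a Mannich base (enolate aminomethylation, quaternisation, Hofmann-type elimination) C14 is the only enolisable carbon because C10 and C13 are quaternary, and the C3 hydroxyl is carried as its alkoxide.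

Step 19
Reactants: 27 α-methylene lactone alcohol (deacetyl target)
Product: 28 target
Conditions: Ac2O, DMAP (cat.), pyridine, rt
Reagents that add atoms: acetic anhydride, CC(=O)OC(C)=O
Why: DMAP-catalysed acetylation of the axial C3 alcohol completes the target without touching any stereocentre.

**Compound list**
1 | (S)-7a-methyl-2,3,7,7a-tetrahydro-1H-indene-1,5(6H)-dione | C[C@]12CCC(=O)C=C1CCC2=O | starting material
2 | C10-bromo enedione | C[C@]12CCC(=O)C(Br)=C1CCC2=O | intermediate
3 | enedione C10-carboxylic acid 2-(trimethylsilyl)ethyl ester | C[C@]12CCC(=O)C(C(=O)OCC[Si](C)(C)C)=C1CCC2=O | intermediate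
4 | 2-(2-bromoethyl)-1,3-dioxolane | BrCCC1OCCO1 | starting material
5 | C10-quaternary diketone, alkene at C9=C11, chain anti to the C8 methyl | C[C@]12CCC(=O)[C@@](C(=O)OCC[Si](C)(C)C)(CCC3OCCO3)C1=CCC2=O | intermediate
6 | C12-methyl diketone | C[C@]12CCC(=O)[C@@](C(=O)OCC[Si](C)(C)C)(CCC3OCCO3)C1=C[C@@H](C)C2=O | intermediate
7 | C13 dienyl triflate | C[C@]12CCC(=O)[C@@](C(=O)OCC[Si](C)(C)C)(CCC3OCCO3)C1=CC(C)=C2OS(=O)(=O)C(F)(F)F | intermediate
8 | methyl dienoate ketone | C[C@]12CCC(=O)[C@@](C(=O)OCC[Si](C)(C)C)(CCC3OCCO3)C1=CC(C)=C2C(=O)OC | intermediate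
9 | 2-methylpropanal | CC(C)C=O | starting material
10 | C6 aldol adduct, side chain anti to the C8 methyl | C[C@]12C[C@@H]([C@@H](O)C(C)C)C(=O)[C@@](C(=O)OCC[Si](C)(C)C)(CCC3OCCO3)C1=CC(C)=C2C(=O)OC | intermediate
11 | seven-membered hydroxy lactone | C[C@]12C[C@@H]([C@@H](O)C(C)C)OC(=O)[C@@](C(=O)OCC[Si](C)(C)C)(CCC3OCCO3)C1=CC(C)=C2C(=O)OC | intermediate
12 | seven-membered lactone bearing 2-methylprop-1-enyl on C6 | C[C@]12C[C@@H](C=C(C)C)OC(=O)[C@@](C(=O)OCC[Si](C)(C)C)(CCC3OCCO3)C1=CC(C)=C2C(=O)OC | intermediate
13 | C12,C13-dihydro ester, C12 methyl syn to the C8 methyl | C[C@]12C[C@@H](C=C(C)C)OC(=O)[C@@](C(=O)OCC[Si](C)(C)C)(CCC3OCCO3)C1=C[C@H](C)[C@@H]2C(=O)OC | intermediate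
14 | tert-butyl bromoacetate | CC(C)(C)OC(=O)CBr | starting material
15 | C13-quaternary diester, C14 anti to the C8 methyl | C[C@]12C[C@@H](C=C(C)C)OC(=O)[C@@](C(=O)OCC[Si](C)(C)C)(CCC3OCCO3)C1=C[C@H](C)[C@]2(CC(=O)OC(C)(C)C)C(=O)OC | intermediate
16 | C11 iodo lactone | C[C@]12C[C@@H](C=C(C)C)OC(=O)[C@@](C(=O)OCC[Si](C)(C)C)(CCC3OCCO3)[C@@]14OC(=O)C[C@]2(C(=O)OC)[C@@H](C)[C@H]4I | intermediate
17 | tricyclic bis-lactone (rings C and D plus the seven-membered lactone) | C[C@]12C[C@@H](C=C(C)C)OC(=O)[C@@](C(=O)OCC[Si](C)(C)C)(CCC3OCCO3)[C@@]14OC(=O)C[C@]2(C(=O)OC)C(C)=C4 | intermediate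
18 | C21 carboxylic acid | C[C@]12C[C@@H](C=C(C)C)OC(=O)[C@@](C(=O)O)(CCC3OCCO3)[C@@]14OC(=O)C[C@]2(C(=O)OC)C(C)=C4 | intermediate
19 | aldehyde acid | C[C@]12C[C@@H](C=C(C)C)OC(=O)[C@@](C(=O)O)(CCC=O)[C@@]14OC(=O)C[C@]2(C(=O)OC)C(C)=C4 | intermediate
20 | thiohydroxamate ester | C[C@]12C[C@@H](C=C(C)C)OC(=O)[C@@](C(=O)ON3C=CC=CC3=S)(CCC=O)[C@@]14OC(=O)C[C@]2(C(=O)OC)C(C)=C4 | intermediate
21 | boron alkoxide (C3 epimers) | C1C(=O)O[C@@]23C=C(C)[C@]1(C(=O)OC)[C@@]2(C)C[C@@H]1OC(=O)[C@]32CCC(OB(CC)CC)C(C)(C)[C@@H]12 | intermediate
22 | pentacyclic C3 alcohol (C3 epimers) | C1C(=O)O[C@@]23C=C(C)[C@]1(C(=O)OC)[C@@]2(C)C[C@@H]1OC(=O)[C@]32CCC(O)C(C)(C)[C@@H]12 | intermediate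
23 | pentacyclic C3 ketone | C1C(=O)O[C@@]23C=C(C)[C@]1(C(=O)OC)[C@@]2(C)C[C@@H]1OC(=O)[C@]32CCC(=O)C(C)(C)[C@@H]12 | intermediate
24 | axial C3 alcohol | C1C(=O)O[C@@]23C=C(C)[C@]1(C(=O)OC)[C@@]2(C)C[C@@H]1OC(=O)[C@]32CC[C@H](O)C(C)(C)[C@@H]12 | intermediate
25 | Mannich base (C14 epimers) | CN(C)CC1C(=O)O[C@@]23C=C(C)[C@]1(C(=O)OC)[C@@]2(C)C[C@@H]1OC(=O)[C@]32CC[C@H](O)C(C)(C)[C@@H]12 | intermediate
26 | trimethylammonium iodide (C14 epimers) | [I-].C[N+](C)(C)CC1C(=O)O[C@@]23C=C(C)[C@]1(C(=O)OC)[C@@]2(C)C[C@@H]1OC(=O)[C@]32CC[C@H](O)C(C)(C)[C@@H]12 | intermediate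
27 | α-methylene lactone alcohol (deacetyl target) | C=C1C(=O)O[C@@]23C=C(C)[C@]1(C(=O)OC)[C@@]2(C)C[C@@H]1OC(=O)[C@]32CC[C@H](O)C(C)(C)[C@@H]12 | intermediate
28 | target | C=C1C(=O)O[C@@]23C=C(C)[C@]1(C(=O)OC)[C@@]2(C)C[C@@H]1OC(=O)[C@]32CC[C@H](OC(C)=O)C(C)(C)[C@@H]12 | target

Total step count: 19. Longest linear sequence: 19.

**Steps most likely to fail**

**Step 15 (bears the label).**
- What may go wrong: capture of the C4 radical by the thiocarbonyl group, or transfer of the aldehyde hydrogen to C4, may outrun the reversible addition to C3=O, so that ring A is not closed.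
- The fallback uses known chemistry and sets out from 19. The thiohydroxamate ester 20 is photolysed without BEt3 at ordinary concentration. The chain then ends after the first cyclisation by transfer of the 2-pyridylthio group and gives the tetracyclic tertiary 2-pyridyl sulfide aldehyde F1, in which rings B, C, D and the γ-lactone are closed.
- mCPBA at −78 °C gives the sulfoxide F2. On warming it undergoes syn-elimination to the C5-isopropenyl aldehyde F3.
- Iron-hydride hydrogen-atom transfer (Fe(acac)3, PhSiH3, EtOH, 60 °C) regenerates the C4 radical and closes ring A onto the aldehyde (reductive alkene–carbonyl cyclisation). This comes back to the route at 22.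

**Step 8.**
- What may go wrong: slow addition of the peroxide to the hindered C20 ketone, or migration of C10 in place of C6.
- The fallback replaces oxygen insertion by ring cleavage and relactonisation, and sets out from 8. KN(SiMe3)2 and 2-(phenylsulfonyl)-3-phenyloxaziridine give the C6 α-hydroxy ketone F4.
- NaIO4 in THF–H2O cleaves C20–C6 to the seco aldehyde acid F5.
- Me2C=CHMgBr (2 equiv, THF, −78 °C) adds to the aldehyde and gives the seco hydroxy acid F6. Its C6 epimer is removed after ring closure.
- Yamaguchi lactonisation (2,4,6-trichlorobenzoyl chloride, NEt3; DMAP, toluene) comes back to the route at 12.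

**Step 12.**
- What may go wrong: poor access of the iodonium ion to the face of C9=C11 that carries the C8 and C12 methyl groups, or consumption of the C5=C4 alkene by iodine.
- The fallback installs the C9 oxygen with a small reagent on the open face before the C5=C4 alkene exists, and sets out from 11. Et3SiCl and imidazole give the triethylsilyl ether F7.
- The conditions of step 10 give the 1,4-reduction product F8, and those of step 11 give the C13-alkylated diester F9.
- Photooxygenation (O2, tetraphenylporphyrin, light; Schenck ene reaction) abstracts H12 and gives the C9 allylic hydroperoxide F10. PPh3 reduces it to the C9 allylic alcohol F11.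
- CF3CO2H in CH2Cl2 at 0 °C removes the tert-butyl and silyl groups and closes ring D to the δ-lactone carrying the free C5 hydroxyl, F12.
- The Burgess dehydration of step 9 then comes back to the route at 17.

Further compounds
F1 | step 15 | tetracyclic tertiary 2-pyridyl sulfide aldehyde | C1C(=O)O[C@@]23C=C(C)[C@]1(C(=O)OC)[C@@]2(C)C[C@@H]1OC(=O)[C@@]3(CCC=O)[C@H]1C(C)(C)Sc1ccccn1
F2 | step 15 | sulfoxide of F1 | C1C(=O)O[C@@]23C=C(C)[C@]1(C(=O)OC)[C@@]2(C)C[C@@H]1OC(=O)[C@@]3(CCC=O)[C@H]1C(C)(C)S(=O)c1ccccn1
F3 | step 15 | C5-isopropenyl aldehyde | C1C(=O)O[C@@]23C=C(C)[C@]1(C(=O)OC)[C@@]2(C)C[C@@H]1OC(=O)[C@@]3(CCC=O)[C@H]1C(C)=C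
F4 | step 8 | C6 α-hydroxy ketone (C6 epimers) | C[C@]12CC(O)C(=O)[C@@](C(=O)OCC[Si](C)(C)C)(CCC3OCCO3)C1=CC(C)=C2C(=O)OC
F5 | step 8 | seco aldehyde acid | C[C@@]1(CC=O)C(C(=O)OC)=C(C)C=C1[C@](C(=O)O)(C(=O)OCC[Si](C)(C)C)CCC1OCCO1
F6 | step 8 | seco hydroxy acid | C[C@@]1(C[C@H](O)C=C(C)C)C(C(=O)OC)=C(C)C=C1[C@](C(=O)O)(C(=O)OCC[Si](C)(C)C)CCC1OCCO1
F7 | step 12 | triethylsilyl ether of 11 | C[C@]12C[C@@H]([C@@H](O[Si](CC)(CC)CC)C(C)C)OC(=O)[C@@](C(=O)OCC[Si](C)(C)C)(CCC3OCCO3)C1=CC(C)=C2C(=O)OC
F8 | step 12 | 1,4-reduction product of F7 | C[C@]12C[C@@H]([C@@H](O[Si](CC)(CC)CC)C(C)C)OC(=O)[C@@](C(=O)OCC[Si](C)(C)C)(CCC3OCCO3)C1=C[C@H](C)[C@@H]2C(=O)OC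
F9 | step 12 | C13-alkylated diester | C[C@]12C[C@@H]([C@@H](O[Si](CC)(CC)CC)C(C)C)OC(=O)[C@@](C(=O)OCC[Si](C)(C)C)(CCC3OCCO3)C1=C[C@H](C)[C@]2(CC(=O)OC(C)(C)C)C(=O)OC
F10 | step 12 | C9 allylic hydroperoxide | C[C@]12C[C@@H]([C@@H](O[Si](CC)(CC)CC)C(C)C)OC(=O)[C@@](C(=O)OCC[Si](C)(C)C)(CCC3OCCO3)[C@]1(OO)C=C(C)[C@]2(CC(=O)OC(C)(C)C)C(=O)OC
F11 | step 12 | C9 allylic alcohol | C[C@]12C[C@@H]([C@@H](O[Si](CC)(CC)CC)C(C)C)OC(=O)[C@@](C(=O)OCC[Si](C)(C)C)(CCC3OCCO3)[C@]1(O)C=C(C)[C@]2(CC(=O)OC(C)(C)C)C(=O)OC
F12 | step 12 | δ-lactone carrying the free C5 hydroxyl | C[C@]12C[C@@H]([C@@H](O)C(C)C)OC(=O)[C@@](C(=O)OCC[Si](C)(C)C)(CCC3OCCO3)[C@@]14OC(=O)C[C@]2(C(=O)OC)C(C)=C4
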